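All runs were generated by integration from invented constants; noise was put on by code.

You cannot tell from one curve that rises and then lies flat whether the enzyme has died or the flask has reached a balance, but you can count what each enzyme has done.

all flasks: substrate 10 mM; enzyme 0.066 mol%
- autumn: impurity 3 µM; the very flask that is asked about, followed so far
- flask: impurity 3.0 µM; time 15 h

- autumn (time / min: target / %): 80.0: 29.6; 240: 34.7; 480: 35.1; 600: 34.9; 900: 34.3

(scatter of a reading: 0.5 percentage points)

- removed target is counted in
- additions bring no volume worth counting

- epsilon: at 15 h add substrate, 50.0% of the amount charged, then wait 5.0 h
- eta: at 15 h add enzyme, 50.0% of the amount charged, then wait 5.0 h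
- alpha: at 15 h take out 90% of the target then present, then wait 5.0 h
- zeta: change nothing and wait 5.0 h more

* target, in percent of the substrate first charged, at 15 h
* the option that brings most further target ("none" if no option brings more than 2 percentage points) (epsilon / eta / alpha / zeta / none)
* target present, with what was taken out counted in, in percent of the substrate first charged, after epsilon
* target present, with what was taken out counted in, in percent of the substrate first charged, after eta

The last four readings of the autumn run, which is this flask followed so far, are flat within their scatter and average 34.8%, so that is my figure for the target at 15 h. The charge holds 6.60 µM of enzyme and 3.0 µM of impurity. If each impurity molecule takes one enzyme out of use, 3.60 µM of enzyme remains usable. Dividing the target made by that amount gives 965. Call this N, the target made per usable enzyme before it dies, a turnover number.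

Now freeze N and read the options off it. If the enzyme is dead, epsilon and alpha bring nothing. Eta adds 3.30 µM of enzyme, and, assuming no impurity remains and N holds for the new enzyme, I reckon a gain of 32 percentage points, which makes 66.8%. Yet one number is not enough: a flask stopped by balance shows the same N, so death is my bet and not a reading.

The forecast says “I therefore favour equilibrium”. It gives 34.8% now, 52% after epsilon and 35% after eta, with alpha as the best option, so it parts from my choice of eta.

The flask gives 35.2% at 15 h, 35.2% after epsilon and 43.7% after eta. The best option is eta, worth 8.5 points.

    complex ⇌ enzyme + target (K = 0.0130 M, k = 59.0 min⁻¹)
    substrate + enzyme ⇌ complex (K = 99.0 L mol⁻¹, k = 11000 L mol⁻¹ s⁻¹)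
    enzyme + impurity → spent catalyst A (k = 3.70 × 10⁵ L mol⁻¹ s⁻¹)
    target + enzyme ⇌ isomer of the product + enzyme, rate k4*[enzyme]*[target] forward; the back reaction follows from the equilibrium constant (K = 0.470, k = 2400 L mol⁻¹ min⁻¹)
    complex → spent catalyst B (k = 0.0410 min⁻¹)

In this flask the impurity had turned 45.5% of the enzyme charged into spent catalyst A by 90.0 min, while substrate passed through the complex to target. By 450 min the complex had left 54.5% of the enzyme charged as spent catalyst B, with target at 35.2% and isomer of the product at 4.97%. The enzyme added in eta brought a net 259 of target per enzyme, against an N of 965. In the neighbour flask with 6.0 mM of substrate, N foretells 15.4% of target at 15 h, and that flask holds 19.8%.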